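**Retrosynthetic overview** (indene numbering: C1(H)Me, C2=C3(Et), C3a(H), C4(Me)(CO2H), C5(Me)(phenylbutadienyl), C6=C7(Me), C7a(H))
- Endgame: the acid comes from a 2-(trimethylsilyl)ethyl (TMSE) ester. The C3 ethyl group and the C2=C3 alkene come from the C3 enol triflate of a trans-hydrindenone by Negishi coupling.
- Key cut: in the six-membered ring, the C6=C7 alkene flanked by the σ-bonds C7a–C3a and C5–C4 is a Diels–Alder retron, and C3–C2–C1 bridges C3a and C7a. Cutting both σ-bonds opens both rings to an acyclic 4-oxo-2,7,9,11,13-pentaenoate.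
- Forward, one thermal intramolecular Diels–Alder reaction (IMDA) closes both rings, joins the vicinal quaternary carbons C4 and C5, and sets C3a, C4, C5 and C7a from the single C1 stereocentre through A(1,3) strain with the C7 methyl group. The C3 ketone is the second activator and the later handle for the ethyl group.
- Precursor: the C3–C3a bond is made by Nozaki–Hiyama–Kishi coupling and oxidation. The tetraene comes from two formyl-ylide Wittig homologations and a cinnamyl HWE olefination on (R)-methylsuccinic acid 4-methyl ester, the only chirality bought.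
- Ring order: the chain stays acyclic up to the key step, where both rings form in the same event.

Key step: step 9

Assumption: the carbinol centre made in step 7 is left uncontrolled because step 8 erases it. Compounds 1, 4, 7 and 11 are taken as catalogue compounds (11 is otherwise two steps from diethyl methylmalonate and iodoform).

**Step 1**
Reactants: 1 (R)-4-methoxy-2-methyl-4-oxobutanoic acid
Product: 3 methyl (R)-3-methyl-4-oxobutanoate, via acid chloride 2 (not isolated)
Conditions: (COCl)2, cat. DMF, CH2Cl2, 0 °C to rt, evaporate; LiAlH(OtBu)3, THF, −78 °C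
Reagents that add atoms: none
Why: Acid chloride formation followed by partial reduction with the bulky hydride LiAlH(OtBu)3 should stop at the aldehyde and spare the methyl ester, and with no base present the purchased stereocentre is kept.

**Step 2**
Reactants: 3 methyl (R)-3-methyl-4-oxobutanoate; 4 2-(triphenylphosphoranylidene)propanal
Product: 5 methyl (3R,4E)-3,5-dimethyl-6-oxohex-4-enoate
Conditions: toluene, 70 °C
Reagents that add atoms: none
Why: Wittig olefination with the stabilised formyl ylide should give the (E)-trisubstituted enal, and the neutral medium should not epimerise the α-methyl aldehyde before it reacts.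

**Step 3**
Reactants: 5 methyl (3R,4E)-3,5-dimethyl-6-oxohex-4-enoate; 4 2-(triphenylphosphoranylidene)propanal
Product: 6 methyl (3R,4E,6E)-3,5,7-trimethyl-8-oxoocta-4,6-dienoate
Conditions: toluene, 110 °C
Reagents that add atoms: none
Why: A second Wittig homologation with the same stabilised ylide is E-selective, and the dienal formed is less electrophilic than the enal, so chain growth should stop after one unit.

**Step 4**
Reactants: 6 methyl (3R,4E,6E)-3,5,7-trimethyl-8-oxoocta-4,6-dienoate; 7 diethyl (E)-cinnamylphosphonate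
Product: 9 methyl (3R,4E,6E,8E,10E)-3,5,7-trimethyl-11-phenylundeca-4,6,8,10-tetraenoate, via lithiated phosphonate 8 (not isolated)
Conditions: 7, LiHMDS, THF, −78 °C; then 6, −78 °C to rt, dark
Reagents that add atoms: none
Why: Horner–Wadsworth–Emmons olefination with the preformed allylic phosphonate anion should give the new disubstituted alkene as the E isomer and should attack the aldehyde much faster than the methyl ester.

**Step 5**
Reactants: 9 methyl (3R,4E,6E,8E,10E)-3,5,7-trimethyl-11-phenylundeca-4,6,8,10-tetraenoate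
Product: 10 (3R,4E,6E,8E,10E)-3,5,7-trimethyl-11-phenylundeca-4,6,8,10-tetraenal
Conditions: DIBAL-H (1.05 equiv), CH2Cl2, −78 °C; aqueous work-up
Reagents that add atoms: none
Why: Low-temperature DIBAL-H reduction of a methyl ester stops at the aldehyde level, the polyene is inert, and the stereocentre is β to the carbonyl and cannot epimerise.

**Step 6**
Reactants: 11 (E)-3-iodo-2-methylprop-2-enoic acid
Product: 12 2-(trimethylsilyl)ethyl (E)-3-iodo-2-methylprop-2-enoate
Conditions: Me3SiCH2CH2OH, DCC, cat. DMAP, CH2Cl2, 0 °C to rt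
Reagents that add atoms: 2-(trimethylsilyl)ethanol, C[Si](C)(C)CCO
Why: Steglich esterification installs an ester that can later be cleaved at silicon, away from what will become a very hindered carbonyl, and leaves the alkene geometry untouched.

**Step 7**
Reactants: 10 (3R,4E,6E,8E,10E)-3,5,7-trimethyl-11-phenylundeca-4,6,8,10-tetraenal; 12 2-(trimethylsilyl)ethyl (E)-3-iodo-2-methylprop-2-enoate
Product: 14 2-(trimethylsilyl)ethyl (2E,4RS,6R,7E,9E,11E,13E)-4-hydroxy-2,6,8,10-tetramethyl-14-phenyltetradeca-2,7,9,11,13-pentaenoate, via alkenylchromium(III) species 13 (not isolated)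
Conditions: CrCl2 (4 equiv), NiCl2 (2 mol %), DMF, rt, dark
Reagents that add atoms: none
Why: The Nozaki–Hiyama–Kishi reaction turns the vinyl iodide into an alkenylchromium reagent with retention of the E geometry, and this adds only to the aldehyde and tolerates the ester and the polyene.

**Step 8**
Reactants: 14 2-(trimethylsilyl)ethyl (2E,4RS,6R,7E,9E,11E,13E)-4-hydroxy-2,6,8,10-tetramethyl-14-phenyltetradeca-2,7,9,11,13-pentaenoate
Product: 15 2-(trimethylsilyl)ethyl (2E,6R,7E,9E,11E,13E)-2,6,8,10-tetramethyl-4-oxo-14-phenyltetradeca-2,7,9,11,13-pentaenoate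
Conditions: Dess–Martin periodinane, CH2Cl2, 0 °C
Reagents that add atoms: none
Why: Dess–Martin oxidation of the allylic alcohol is mild and nearly neutral, merges both carbinol epimers into one enone, and so unmasks the doubly activated dienophile only at this point.

**Step 9**
Reactants: 15 2-(trimethylsilyl)ethyl (2E,6R,7E,9E,11E,13E)-2,6,8,10-tetramethyl-4-oxo-14-phenyltetradeca-2,7,9,11,13-pentaenoate
Product: 16 2-(trimethylsilyl)ethyl (1R,3aS,4R,5S,7aS)-1,4,5,7-tetramethyl-3-oxo-5-[(1E,3E)-4-phenylbuta-1,3-dien-1-yl]-2,3,3a,4,5,7a-hexahydro-1H-indene-4-carboxylate (trans-fused)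
Conditions: toluene (5 mM), cat. BHT, 80 °C, argon, dark
Reagents that add atoms: none
Why: A concerted, asynchronous thermal [4π+2π] cycloaddition (type-1 intramolecular Diels–Alder reaction) of the (7E,9E)-diene C7=C8–C9=C10 onto the (2E)-alkene C2=C3, whose LUMO is lowered by the ester on C2 and the ketone on C3, forms the σ-bonds C3–C7 and C2–C10 and moves the alkene to C8=C9. The closest known reaction type is the thermal IMDA of (E,E,E)-1,6,8-nonatrienes with a terminal ester, which is known to give trans-hydrindenes and to join two fully substituted carbons in polyketide chains of this substitution pattern. The six-membered ring is the cycloaddition ring itself (both new bonds), and the five-membered ring C3–C4–C5–C6–C7 is closed by the C3–C7 bond through the three-atom tether, the only fused mode so short a tether allows. C4 and C5 of 16 follow from suprafacial addition to the E-alkene and the E,E-diene (ester cis to dienyl, methyl cis to methyl), the trans relation of C3a–H and C7a–H follows from the transition state with the ester endo and the tether exo, and the absolute sense of all four follows from the C6 stereocentre of 15, because A(1,3) strain with the C8 methyl group holds C6–H in the diene plane, so the tether reaches only one diene face and the C6 methyl group ends up cis to C7a–H. The step needs endo(ester) over endo(ketone) selectivity and site selectivity within the tetraene: a ketone in a three-atom tether is twisted out of conjugation with C2=C3 in either transition state and should not compete for the endo position, and only C7 lies within reach of C3, which fixes C10 as the partner of C2. The 1,3-repulsion between the C8 and C10 methyl groups destabilises the s-trans diene and should raise the share of the reactive s-cis conformer, while high dilution suppresses the intermolecular reaction.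

**Step 10**
Reactants: 16 2-(trimethylsilyl)ethyl (1R,3aS,4R,5S,7aS)-1,4,5,7-tetramethyl-3-oxo-5-[(1E,3E)-4-phenylbuta-1,3-dien-1-yl]-2,3,3a,4,5,7a-hexahydro-1H-indene-4-carboxylate
Product: 18 2-(trimethylsilyl)ethyl (1S,3aS,4R,5S,7aS)-1,4,5,7-tetramethyl-5-[(1E,3E)-4-phenylbuta-1,3-dien-1-yl]-3-(trifluoromethylsulfonyloxy)-3a,4,5,7a-tetrahydro-1H-indene-4-carboxylate, via potassium enolate 17 (not isolated)
Conditions: KHMDS, THF, −78 °C; then PhNTf2, −78 to 0 °C
Reagents that add atoms: N-phenylbis(trifluoromethanesulfonimide), O=S(=O)(N(c1ccccc1)S(=O)(=O)C(F)(F)F)C(F)(F)F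
Why: Kinetic enolisation should take the accessible C2 methylene proton rather than the tertiary C3a–H next to the quaternary C4, so O-triflation fixes the C2=C3 alkene without touching the ring fusion (the C1 descriptor changes only through CIP priorities).

**Step 11**
Reactants: 18 2-(trimethylsilyl)ethyl (1S,3aS,4R,5S,7aS)-1,4,5,7-tetramethyl-5-[(1E,3E)-4-phenylbuta-1,3-dien-1-yl]-3-(trifluoromethylsulfonyloxy)-3a,4,5,7a-tetrahydro-1H-indene-4-carboxylate
Product: 19 2-(trimethylsilyl)ethyl (1R,3aR,4R,5S,7aS)-3-ethyl-1,4,5,7-tetramethyl-5-[(1E,3E)-4-phenylbuta-1,3-dien-1-yl]-3a,4,5,7a-tetrahydro-1H-indene-4-carboxylate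
Conditions: Et2Zn, Pd(dppf)Cl2 (5 mol %), THF, 50 °C
Reagents that add atoms: diethylzinc, CC[Zn]CC
Why: Negishi coupling of an alkenyl triflate with a dialkylzinc under a wide-bite-angle bisphosphine favours reductive elimination over β-hydride elimination, and the hindered ester and the unactivated polyene are inert to the zinc reagent.

**Step 12**
Reactants: 19 2-(trimethylsilyl)ethyl (1R,3aR,4R,5S,7aS)-3-ethyl-1,4,5,7-tetramethyl-5-[(1E,3E)-4-phenylbuta-1,3-dien-1-yl]-3a,4,5,7a-tetrahydro-1H-indene-4-carboxylate
Product: 21 22-nor-zyggomphic acid B, via tetrabutylammonium carboxylate 20 (not isolated)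
Conditions: TBAF, THF, rt; then 0.5 M aq. HCl
Reagents that add atoms: none
Why: Fluoride attacks silicon and triggers β-fragmentation of the TMSE ester, so the cleavage does not depend on access to the carbonyl flanked by C5 and C3a, and no stereocentre or alkene is affected.

**Compound list**
1 | (R)-4-methoxy-2-methyl-4-oxobutanoic acid | COC(=O)C[C@@H](C)C(=O)O | starting material
2 | methyl (R)-4-chloro-3-methyl-4-oxobutanoate | COC(=O)C[C@@H](C)C(=O)Cl | intermediate
3 | methyl (R)-3-methyl-4-oxobutanoate | COC(=O)C[C@@H](C)C=O | intermediate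
4 | 2-(triphenylphosphoranylidene)propanal | CC(C=O)=P(c1ccccc1)(c1ccccc1)c1ccccc1 | starting material
5 | methyl (3R,4E)-3,5-dimethyl-6-oxohex-4-enoate | COC(=O)C[C@@H](C)/C=C(\C)C=O | intermediate
6 | methyl (3R,4E,6E)-3,5,7-trimethyl-8-oxoocta-4,6-dienoate | COC(=O)C[C@@H](C)/C=C(\C)/C=C(\C)C=O | intermediate
7 | diethyl (E)-cinnamylphosphonate | CCOP(=O)(OCC)C/C=C/c1ccccc1 | starting material
8 | lithiated diethyl cinnamylphosphonate | [Li+].CCOP(=O)(OCC)[CH-]/C=C/c1ccccc1 | intermediate
9 | methyl (3R,4E,6E,8E,10E)-3,5,7-trimethyl-11-phenylundeca-4,6,8,10-tetraenoate | COC(=O)C[C@@H](C)/C=C(\C)/C=C(\C)/C=C/C=C/c1ccccc1 | intermediate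
10 | (3R,4E,6E,8E,10E)-3,5,7-trimethyl-11-phenylundeca-4,6,8,10-tetraenal | O=CC[C@@H](C)/C=C(\C)/C=C(\C)/C=C/C=C/c1ccccc1 | intermediate
11 | (E)-3-iodo-2-methylprop-2-enoic acid | OC(=O)/C(C)=C/I | starting material
12 | 2-(trimethylsilyl)ethyl (E)-3-iodo-2-methylprop-2-enoate | C[Si](C)(C)CCOC(=O)/C(C)=C/I | intermediate
13 | (E)-alkenylchromium(III) dichloride derived from 12 | C[Si](C)(C)CCOC(=O)/C(C)=C/[Cr](Cl)Cl | intermediate
14 | 2-(trimethylsilyl)ethyl (2E,4RS,6R,7E,9E,11E,13E)-4-hydroxy-2,6,8,10-tetramethyl-14-phenyltetradeca-2,7,9,11,13-pentaenoate | C[Si](C)(C)CCOC(=O)/C(C)=C/C(O)C[C@@H](C)/C=C(\C)/C=C(\C)/C=C/C=C/c1ccccc1 | intermediate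
15 | 2-(trimethylsilyl)ethyl (2E,6R,7E,9E,11E,13E)-2,6,8,10-tetramethyl-4-oxo-14-phenyltetradeca-2,7,9,11,13-pentaenoate | C[Si](C)(C)CCOC(=O)/C(C)=C/C(=O)C[C@@H](C)/C=C(\C)/C=C(\C)/C=C/C=C/c1ccccc1 | intermediate
16 | TMSE (1R,3aS,4R,5S,7aS)-1,4,5,7-tetramethyl-3-oxo-5-[(1E,3E)-4-phenylbuta-1,3-dienyl]-2,3,3a,4,5,7a-hexahydro-1H-indene-4-carboxylate | O=C1C[C@@H](C)[C@@H]2C(C)=C[C@](C)(/C=C/C=C/c3ccccc3)[C@](C)(C(=O)OCC[Si](C)(C)C)[C@@H]12 | intermediate
17 | potassium C2=C3 enolate of 16 | [K+].[O-]C1=C[C@@H](C)[C@@H]2C(C)=C[C@](C)(/C=C/C=C/c3ccccc3)[C@](C)(C(=O)OCC[Si](C)(C)C)[C@@H]12 | intermediate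
18 | C3 enol triflate of 16, (1S,3aS,4R,5S,7aS) | O=S(=O)(OC1=C[C@@H](C)[C@@H]2C(C)=C[C@](C)(/C=C/C=C/c3ccccc3)[C@](C)(C(=O)OCC[Si](C)(C)C)[C@@H]12)C(F)(F)F | intermediate
19 | TMSE ester of the target, (1R,3aR,4R,5S,7aS) | CCC1=C[C@@H](C)[C@@H]2C(C)=C[C@](C)(/C=C/C=C/c3ccccc3)[C@](C)(C(=O)OCC[Si](C)(C)C)[C@@H]12 | intermediate
20 | tetrabutylammonium salt of the target acid | CCC1=C[C@@H](C)[C@@H]2C(C)=C[C@](C)(/C=C/C=C/c3ccccc3)[C@](C)(C(=O)[O-])[C@@H]12.CCCC[N+](CCCC)(CCCC)CCCC | intermediate
21 | 22-nor-zyggomphic acid B, (1R,3aR,4R,5S,7aS)-3-ethyl-1,4,5,7-tetramethyl-5-[(1E,3E)-4-phenylbuta-1,3-dien-1-yl]-3a,4,5,7a-tetrahydro-1H-indene-4-carboxylic acid | CCC1=C[C@@H](C)[C@@H]2C(C)=C[C@](C)(/C=C/C=C/c3ccccc3)[C@](C)(C(=O)O)[C@@H]12 | target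

**Total step count:** 12. **Longest linear sequence:** 11 (steps 1–5 and 7–12).

**Steps most likely to fail**

1. Step 9 (IMDA). The endo/exo selectivity may erode if the tether carbonyl does compete with the ester for the endo position. The doubly activated alkene may also react intermolecularly or polymerise before the demanding bond between two fully substituted carbons can form. The fallback sets out from 14 and comes back at 16, with oxidation and cycloaddition in inverted order. Alcohol 14 (both carbinol epimers) has the ester as its only activating group and an sp3 tether carbon next to the dienophile, which is the substrate class with the closest precedent. It is heated in dilute toluene with BHT at 110 °C to give the trans-fused hydrindenol F1. Dess–Martin oxidation of both carbinol epimers of hydrindenol F1 then converges on 16.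

2. Step 3 (second Wittig homologation). The deactivated enal may react sluggishly, the product may be homologated further, and long heating may erode the E geometry. The fallback sets out from 3 and comes back at 9, and it builds the C5–C6 bond by cross-coupling instead of the C6=C7 alkene by olefination.
   - Aldehyde 3 is converted with CBr4/PPh3 into the dibromoalkene F2.
   - Commercial (2E,4E)-5-phenylpenta-2,4-dienal gives the dienyne F3 with the Ohira–Bestmann reagent.
   - Zr-catalysed carboalumination of F3 (Me3Al, Cp2ZrCl2) gives the alkenylalane F4.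
   - After addition of ZnBr2, F4 is coupled under Pd(DPEphos)Cl2 catalysis with the bromine of F2 that is trans to the chain, to give the (Z)-bromotetraene F5.
   - Methylation of F5 with Me2Zn/Pd(PtBu3)2 with retention gives 9.

3. Step 11 (ethylation of the triflate). Oxidative addition and transmetalation may be slow at the triflate next to the ring fusion, so β-hydride elimination from ethylpalladium could lead to reduction instead of coupling. The fallback sets out from 16 and comes back at 19 without a cross-coupling. Organocerium addition (EtMgBr, CeCl3, THF, −78 °C) to the ketone gives the tertiary carbinol F6. Dehydration of F6 with the Burgess reagent, directed towards the C2 methylene and away from the hindered C3a–H, gives 19.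

**Further compounds**
F1 | step 9 | TMSE (1R,3RS,3aS,4R,5S,7aS)-3-hydroxy-1,4,5,7-tetramethyl-5-[(1E,3E)-4-phenylbuta-1,3-dienyl]-2,3,3a,4,5,7a-hexahydro-1H-indene-4-carboxylate | OC1C[C@@H](C)[C@@H]2C(C)=C[C@](C)(/C=C/C=C/c3ccccc3)[C@](C)(C(=O)OCC[Si](C)(C)C)[C@@H]12
F2 | step 3 | methyl (R)-5,5-dibromo-3-methylpent-4-enoate | COC(=O)C[C@@H](C)C=C(Br)Br
F3 | step 3 | [(1E,3E)-hexa-1,3-dien-5-yn-1-yl]benzene | C#C/C=C/C=C/c1ccccc1
F4 | step 3 | dimethyl[(1E,3E,5E)-2-methyl-6-phenylhexa-1,3,5-trien-1-yl]alane | C[Al](C)/C=C(\C)/C=C/C=C/c1ccccc1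
F5 | step 3 | methyl (3R,4Z,6E,8E,10E)-5-bromo-3,7-dimethyl-11-phenylundeca-4,6,8,10-tetraenoate | COC(=O)C[C@@H](C)/C=C(\Br)/C=C(\C)/C=C/C=C/c1ccccc1
F6 | step 11 | TMSE 3-ethyl-3-hydroxy-1,4,5,7-tetramethyl-5-[(1E,3E)-4-phenylbuta-1,3-dienyl]-2,3,3a,4,5,7a-hexahydro-1H-indene-4-carboxylate (ring stereocentres as in 16, carbinol centre open) | CCC1(O)C[C@@H](C)[C@@H]2C(C)=C[C@](C)(/C=C/C=C/c3ccccc3)[C@](C)(C(=O)OCC[Si](C)(C)C)[C@@H]12
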